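Take the first reading of these runs as a mean over a fading rate, not as a first rate.

the same everywhere: catalyst 0.800 mM

| run | starting material | partner | time |
|---|---|---|---|
| Saturday's | 80.0 mM | 240 mM |  |
| Friday's | 40.0 mM | 200 mM |  |
| Sunday's | 40.0 mM | 240 mM |  |
| Thursday's | 80.0 mM | 120 mM |  |
| Wednesday's | 12.0 mM | 240 mM | 130 h |

- Saturday's run (time / h: [starting material] / mM): 4.7: 73.21; 14: 66.51; 27: 61.54; 43: 58.36; 61: 56.31; 82: 54.89; 100: 54.26; 130: 53.81
- Friday's run (time / h: [starting material] / mM): 4.7: 36.77; 14: 33.70; 27: 31.65; 43: 30.36; 61: 29.41; 82: 28.63; 100: 27.74; 130: 27.53
- Sunday's run (time / h: [starting material] / mM): 4.7: 36.44; 14: 33.36; 27: 31.21; 43: 30.05; 61: 28.79; 82: 27.68; 100: 27.56; 130: 26.79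
- Thursday's run (time / h: [starting material] / mM): 4.7: 75.81; 14: 70.95; 27: 67.02; 43: 64.47; 61: 62.80; 82: 61.16; 100: 60.71; 130: 59.89

(standard deviation of a reading: 0.2 mM)

- the power of [partner] that the first rate follows, about the charge of the Saturday's run; measure it at two percent of starting material made into product
- the power of [starting material] that the first rate follows, about the charge of the Saturday's run; measure it at two percent of starting material made into product (one fixed amount of product, the same in the runs compared)
- starting material in the Wednesday's run at 130 h, as a share of the starting material charged

- Overall: starting material + partner -> product, with catalyst as catalyst.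
- Constant volume, constant temperature.
- A reading of a species includes what of it is bound.
- An order is taken over about fifteen percent of the charge, up and down.

1. I worked in shares of the charge. At the last reading the Saturday's run kept 67.3% of its charge. The Sunday's run, with half that charge and the same partner, kept 67.0%. So I took the loss as first order in starting material, with an order near one, and for the Wednesday's run, which has the same partner, I reckoned 67.1% left.

2. The constant here is the log of what stood before an interval over what stood after it, per hour of the interval, a pseudo-first-order constant. In the Saturday's run it fell from 0.0189 h⁻¹ over the first interval to 0.0103 h⁻¹ over the second, about half. In the Thursday's run it fell from 0.0114 h⁻¹ to 0.00712 h⁻¹.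

3. I held two limits against this. In the first, the rate stays steady up to the first reading, and the ratio of the first log losses is the ratio of first rates. For the Saturday's and Thursday's runs that gives an order in partner of 0.721. In the second, the rate has faded long before the first reading and the faster run also fades sooner in step, so the first log losses draw together and the order read tends to zero. I put the real flask between them, so I expected the order in partner to stand above 0.721.

4. Taking the constant to fall as one over time plus a fixed term, the Saturday's two intervals gave 6.10 h as a reading. This is the fading time, the hours after the start in which the constant falls to half its opening value. The Thursday's run, with less partner, read longer than the Saturday's, at 9.19 h.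

5. The opening constant is the first log loss over the fading time times ln(1 + first time/fading time). That gave 0.0255 h⁻¹ for the Saturday's run and 0.0142 h⁻¹ for the Thursday's. My order in partner across those two charges was 0.845.

6. The forecast gave 0.62 for partner, 1 for starting material and 66.5% for the Wednesday's run, and its ground for partner was a ratio of 1.62 at the first reading “Saturday/Thursday gives 1.62 for doubled partner, an order near 0.7”. My partner order stood higher than its value.

The flask gave 1.0 for partner, 0.96 for starting material and 67.9% for the Wednesday's run.

    catalyst + starting material ⇌ catalyst-substrate complex, settled at all times (5.820 M⁻¹)
    catalyst-substrate complex + partner → product + catalyst + by-product (38.52 M⁻¹ h⁻¹)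
    starting material + partner + product → 2 product (10.30 M⁻² h⁻¹)
    2 partner → lost reagent (0.9792 M⁻¹ h⁻¹)

Where two percent of the Saturday's charge had turned, the Thursday's rate was 0.50 of the Saturday's, with partner charged at half the Saturday's. Carried to the Sunday's run, which had the same partner, the Saturday's fading time of 6.10 h raised the first reading to an opening constant of 0.0268 h⁻¹. The Sunday's rate at that same amount of product, over its charge, was 0.0221 h⁻¹.

The data were generated by integration for substances that don't exist, noise included.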